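**Strategy.** The pyranone ring of the flavanone (O1–C2–C3–C4–C4a–C8a) is not closed as a six-membered ring: it is grown from a five-membered benzofuran-3(2H)-one by a Dowd–Beckwith one-carbon ring expansion. A racemic 2-(iodomethyl)-2-phenylbenzofuranone gives a primary radical that inserts its CH2 (future C3) between C2 and the C4 carbonyl; the migration is driven by the benzylic, O1-stabilised radical left at C2. This planar radical erases the quaternary stereocentre, and a chiral thiol then delivers the hydrogen atom, so both enantiomers of the precursor converge on (2S). The acetyl group of phloroacetophenone fixes the regiochemistry of the A ring; the pyrone arm is attached last.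

Key step: step 7

Remark: compounds 3–13 that carry a stereocentre are racemic; that centre is erased in step 7, where the only stereocentre of the target (C2, S) is set.
Remark: the chiral thiol of step 7 is specified by class (cysteine-derived β-turn peptide thiol); the antipode that delivers hydrogen to the face giving (2S) is to be found by screening.

Step 1
Reactants: 1 1-(2,4,6-trihydroxyphenyl)ethan-1-one
Product: 2 1-[2,4-bis(benzyloxy)-6-hydroxyphenyl]ethan-1-one
Conditions: BnBr (2.1 equiv), K2CO3, DMF, 60 °C
Reagents that add atoms: benzyl bromide, BrCc1ccccc1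
Why: Williamson etherification of the para-OH and one ortho-OH; the second ortho-OH stays free because it is locked in a hydrogen bond to the acetyl carbonyl.

Step 2
Reactants: 2 1-[2,4-bis(benzyloxy)-6-hydroxyphenyl]ethan-1-one; 3 methyl 2-bromo-2-phenylacetate (racemic)
Product: 4 methyl 2-[2-acetyl-3,5-bis(benzyloxy)phenoxy]-2-phenylacetate (racemic)
Conditions: K2CO3, DMF, 45 °C
Reagents that add atoms: none
Why: Williamson etherification (SN2) of the chelated phenoxide with the activated secondary α-bromo ester; this bond decides which oxygen becomes O1, and the mild temperature should avoid aldol closure onto the acetyl group.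

Step 3
Reactants: 4 methyl 2-[2-acetyl-3,5-bis(benzyloxy)phenoxy]-2-phenylacetate
Product: 5 2-[2-acetyl-3,5-bis(benzyloxy)phenoxy]-2-phenylacetic acid (racemic)
Conditions: LiOH·H2O, THF/H2O, rt; then 1 M HCl
Reagents that add atoms: lithium hydroxide, [Li+].[OH-]
Why: Saponification of the methyl ester; benzyl ethers and the aryl ketone are inert to hydroxide at room temperature.

Step 4
Reactants: 5 2-[2-acetyl-3,5-bis(benzyloxy)phenoxy]-2-phenylacetic acid
Product: 7 7-acetyl-4,6-bis(benzyloxy)-2-phenyl-1-benzofuran-3(2H)-one (racemic), via mixed trifluoroacetic anhydride 6 (not isolated)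
Conditions: TFAA, CH2Cl2, 0 °C → rt; aqueous NaHCO3 work-up; product used directly under argon
Reagents that add atoms: none
Why: Intramolecular Friedel–Crafts acylation through the mixed anhydride at the only free position ortho to the ether oxygen (activated by three oxygens), which closes the five-membered ketone with the acetyl group next to the ring oxygen.

Step 5
Reactants: 7 7-acetyl-4,6-bis(benzyloxy)-2-phenyl-1-benzofuran-3(2H)-one; 8 diiodomethane
Product: 9 7-acetyl-4,6-bis(benzyloxy)-2-(iodomethyl)-2-phenyl-1-benzofuran-3(2H)-one (racemic)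
Conditions: NaH (1.05 equiv), THF/DMPU, 0 °C; CH2I2 (5 equiv), 0 → 45 °C
Reagents that add atoms: none
Why: C-alkylation of the stabilised tertiary enolate (C2–H is far more acidic than the acetyl CH3) with excess diiodomethane, the standard entry to Dowd–Beckwith substrates; the peri benzyloxy group shields the enolate oxygen.

Step 6
Reactants: 9 7-acetyl-4,6-bis(benzyloxy)-2-(iodomethyl)-2-phenyl-1-benzofuran-3(2H)-one; 10 acetone
Product: 13 4,6-bis(benzyloxy)-2-(iodomethyl)-7-(3-methylbut-2-enoyl)-2-phenyl-1-benzofuran-3(2H)-one (racemic), via aldol adduct 11 (not isolated), via tertiary mesylate 12 (not isolated)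
Conditions: LiHMDS, THF, −78 °C; acetone, −78 °C; MsCl, Et3N, −78 °C → rt
Reagents that add atoms: none
Why: Directed aldol addition of the methyl ketone lithium enolate (the only enolisable position, since C2 is quaternary) to acetone, then mesylation of the aldolate in the same flask and E1cB elimination to the conjugated enone.

Step 7
Reactants: 13 4,6-bis(benzyloxy)-2-(iodomethyl)-7-(3-methylbut-2-enoyl)-2-phenyl-1-benzofuran-3(2H)-one
Product: 15 (2S)-5,7-bis(benzyloxy)-8-(3-methylbut-2-enoyl)-2-phenyl-2,3-dihydro-4H-chromen-4-one, via ring-expanded C2 radical 14 (not isolated)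
Conditions: Et3SiH (3 equiv), chiral cysteine-peptide thiol (10 mol %), di-tert-butyl hyponitrite (5 mol %), degassed cyclohexane/1,4-dioxane, 50 °C, 0.02 M
Reagents that add atoms: none
Why: Proposed new method: Et3Si• abstracts iodine from 13, the primary radical adds 3-exo-trig to the adjacent ring ketone, and the cyclopropyloxy radical opens by β-scission of the old C2–C(=O) bond (net 1,2-acyl shift) to the six-membered radical 14, which is benzylic and α to O1. The closest known reactions are the Dowd–Beckwith ring expansion (normally run racemic on β-keto esters with tin hydride) and thiol polarity-reversal catalysis of silane reductions, including enantioselective hydrogen-atom transfer from homochiral thiols to prochiral benzylic radicals; their combination on this substrate class is new. The six-membered ring therefore arises by ring expansion (3-exo-trig closure followed by fragmentation), not by a direct six-membered closure. C2 is set under catalyst control, the chiral thiol handing hydrogen to one face of planar 14, so both enantiomers of 13 converge on (2S). The step needs the acyl shift to outrun premature reduction and the intrinsically slower neophyl-type phenyl shift, which the low thiol concentration, the aryl ketone acceptor and the stabilised product radical should secure; it also needs iodine abstraction to outrun silyl-radical attack on the hindered β,β-disubstituted enone.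

Step 8
Reactants: 15 (2S)-5,7-bis(benzyloxy)-8-(3-methylbut-2-enoyl)-2-phenyl-2,3-dihydro-4H-chromen-4-one
Product: 16 (2S)-5,7-dihydroxy-8-(3-methylbut-2-enoyl)-2-phenyl-2,3-dihydro-4H-chromen-4-one
Conditions: BCl3, C6HMe5, CH2Cl2, −78 °C; MeOH/H2O quench at −78 °C
Reagents that add atoms: none
Why: Lewis-acid debenzylation with pentamethylbenzene as benzyl-cation scavenger; both benzyl ethers sit ortho to a carbonyl and should cleave by chelation at −78 °C, leaving the enone and the base-sensitive C2 centre untouched.

Step 9
Reactants: 17 pentan-3-one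
Product: 18 3-(trimethylsilyloxy)pent-2-ene (E/Z mixture)
Conditions: TMSCl, Et3N, DMF, 80 °C
Reagents that add atoms: chlorotrimethylsilane, C[Si](C)(C)Cl
Why: Silyl enol ether formation from a symmetrical ketone under thermodynamic conditions; either alkene isomer serves.

Step 10
Reactants: 18 3-(trimethylsilyloxy)pent-2-ene; 19 malonyl dichloride
Product: 20 6-ethyl-4-hydroxy-5-methyl-2H-pyran-2-one
Conditions: Et2O, −78 °C → rt
Reagents that add atoms: none
Why: Pyrone synthesis by C-acylation of the silyl enol ether with malonyl dichloride, then ring closure of the enol oxygen onto the second acid chloride.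

Step 11
Reactants: 20 6-ethyl-4-hydroxy-5-methyl-2H-pyran-2-one; 21 N,N-dimethylmethyleneiminium iodide (Eschenmoser's salt); 16 (2S)-5,7-dihydroxy-8-(3-methylbut-2-enoyl)-2-phenyl-2,3-dihydro-4H-chromen-4-one
Product: 24 (2S)-6-[(6-ethyl-4-hydroxy-5-methyl-2-oxo-2H-pyran-3-yl)methyl]-5,7-dihydroxy-8-(3-methylbut-2-enoyl)-2-phenyl-2,3-dihydro-4H-chromen-4-one (target), via pyrone Mannich base 22 (not isolated), via pyrone methide 23 (not isolated)
Conditions: 20 + 21 (1.0 equiv), MeCN, rt; then 16, 60 °C
Reagents that add atoms: none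
Why: Mannich reaction at C3 of the pyrone, loss of dimethylamine to the pyrone methide, and conjugate addition of C6 of the phloroglucinol ring (its only free position) in a three-component carba-Betti coupling; no free base is present, so C2 should not epimerise and the enone should not cyclise.

**Compound list**

1 | 1-(2,4,6-trihydroxyphenyl)ethan-1-one (phloroacetophenone) | CC(=O)c1c(O)cc(O)cc1O | starting material
2 | 1-[2,4-bis(benzyloxy)-6-hydroxyphenyl]ethan-1-one | CC(=O)c1c(O)cc(OCc2ccccc2)cc1OCc1ccccc1 | intermediate
3 | methyl 2-bromo-2-phenylacetate (racemic) | COC(=O)C(Br)c1ccccc1 | starting material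
4 | methyl 2-[2-acetyl-3,5-bis(benzyloxy)phenoxy]-2-phenylacetate (racemic) | COC(=O)C(Oc1cc(OCc2ccccc2)cc(OCc2ccccc2)c1C(C)=O)c1ccccc1 | intermediate
5 | 2-[2-acetyl-3,5-bis(benzyloxy)phenoxy]-2-phenylacetic acid (racemic) | OC(=O)C(Oc1cc(OCc2ccccc2)cc(OCc2ccccc2)c1C(C)=O)c1ccccc1 | intermediate
6 | mixed anhydride of 5 with trifluoroacetic acid (not isolated) | O=C(OC(=O)C(F)(F)F)C(Oc1cc(OCc2ccccc2)cc(OCc2ccccc2)c1C(C)=O)c1ccccc1 | intermediate
7 | 7-acetyl-4,6-bis(benzyloxy)-2-phenyl-1-benzofuran-3(2H)-one (racemic) | CC(=O)c1c(OCc2ccccc2)cc(OCc2ccccc2)c2C(=O)C(c3ccccc3)Oc12 | intermediate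
8 | diiodomethane | ICI | starting material
9 | 7-acetyl-4,6-bis(benzyloxy)-2-(iodomethyl)-2-phenyl-1-benzofuran-3(2H)-one (racemic) | CC(=O)c1c(OCc2ccccc2)cc(OCc2ccccc2)c2C(=O)C(CI)(c3ccccc3)Oc12 | intermediate
10 | acetone | CC(C)=O | starting material
11 | 4,6-bis(benzyloxy)-7-(3-hydroxy-3-methylbutanoyl)-2-(iodomethyl)-2-phenyl-1-benzofuran-3(2H)-one, aldol adduct present as its lithium alkoxide (not isolated) | CC(C)(O)CC(=O)c1c(OCc2ccccc2)cc(OCc2ccccc2)c2C(=O)C(CI)(c3ccccc3)Oc12 | intermediate
12 | tertiary methanesulfonate of 11 (not isolated) | CC(C)(OS(C)(=O)=O)CC(=O)c1c(OCc2ccccc2)cc(OCc2ccccc2)c2C(=O)C(CI)(c3ccccc3)Oc12 | intermediate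
13 | 4,6-bis(benzyloxy)-2-(iodomethyl)-7-(3-methylbut-2-enoyl)-2-phenyl-1-benzofuran-3(2H)-one (racemic) | CC(C)=CC(=O)c1c(OCc2ccccc2)cc(OCc2ccccc2)c2C(=O)C(CI)(c3ccccc3)Oc12 | intermediate
14 | 5,7-bis(benzyloxy)-8-(3-methylbut-2-enoyl)-4-oxo-2-phenylchroman-2-yl radical (not isolated) | CC(C)=CC(=O)c1c(OCc2ccccc2)cc(OCc2ccccc2)c2C(=O)C[C](c3ccccc3)Oc12 | intermediate
15 | (2S)-5,7-bis(benzyloxy)-8-(3-methylbut-2-enoyl)-2-phenyl-2,3-dihydro-4H-chromen-4-one | CC(C)=CC(=O)c1c(OCc2ccccc2)cc(OCc2ccccc2)c2C(=O)C[C@@H](c3ccccc3)Oc12 | intermediate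
16 | (2S)-5,7-dihydroxy-8-(3-methylbut-2-enoyl)-2-phenyl-2,3-dihydro-4H-chromen-4-one | CC(C)=CC(=O)c1c(O)cc(O)c2C(=O)C[C@@H](c3ccccc3)Oc12 | intermediate
17 | pentan-3-one | CCC(=O)CC | starting material
18 | 3-(trimethylsilyloxy)pent-2-ene (E/Z mixture) | CC=C(CC)O[Si](C)(C)C | intermediate
19 | malonyl dichloride | O=C(Cl)CC(=O)Cl | starting material
20 | 6-ethyl-4-hydroxy-5-methyl-2H-pyran-2-one | CCc1oc(=O)cc(O)c1C | intermediate
21 | N,N-dimethylmethyleneiminium iodide (Eschenmoser's salt) | C=[N+](C)C.[I-] | starting material
22 | 3-[(dimethylamino)methyl]-6-ethyl-4-hydroxy-5-methyl-2H-pyran-2-one, present as its hydroiodide (not isolated) | CCc1oc(=O)c(CN(C)C)c(O)c1C | intermediate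
23 | 6-ethyl-5-methyl-3-methylidene-2H-pyran-2,4(3H)-dione (not isolated) | CCC1=C(C)C(=O)C(=C)C(=O)O1 | intermediate
24 | (2S)-6-[(6-ethyl-4-hydroxy-5-methyl-2-oxo-2H-pyran-3-yl)methyl]-5,7-dihydroxy-8-(3-methylbut-2-enoyl)-2-phenyl-2,3-dihydro-4H-chromen-4-one | CCc1oc(=O)c(Cc2c(O)c(C(=O)C=C(C)C)c3c(c2O)C(=O)C[C@@H](c2ccccc2)O3)c(O)c1C | target

Total step count: 11. Longest linear sequence: 9 steps (steps 1–8 and 11); steps 9–10 build the pyrone in a side branch.

**Steps most likely to fail**

1. Step 7 (the step carrying the label). The risk is poor facial discrimination in the hydrogen-atom transfer to radical 14, or hydrogen transfer to the primary radical before the acyl shift. The fallback uses known chemistry, sets out from 13 and returns at 15. Tin-hydride Dowd–Beckwith ring expansion (Bu3SnH by syringe pump, AIBN, benzene, 80 °C) should give racemic 5,7-bis(benzyloxy)-8-(3-methylbut-2-enoyl)-2-phenyl-2,3-dihydro-4H-chromen-4-one F1. Kinetic resolution by Rh–TsDPEN asymmetric transfer hydrogenation (HCO2H/Et3N, EtOAc, rt, the ligand antipode that reduces the (2R)-ketone faster), stopped near half conversion, should turn the (2R)-enantiomer into (2R,4R)-5,7-bis(benzyloxy)-8-(3-methylbut-2-enoyl)-2-phenylchroman-4-ol F2. F2 is removed by chromatography, leaving 15. The hindered, cross-conjugated side-chain ketone is expected to be reduced more slowly than the ring ketone, but this would have to be checked.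

2. Step 5. The risk is O-alkylation of the ambident enolate, or a second displacement on the iodomethyl group that bridges two enolates. The fallback sets out from 7 and returns at 9. Base-catalysed aldol addition to formaldehyde (aq. HCHO, cat. Et3N, THF, 0 °C) can only end on carbon, because O-hydroxymethylation is reversible, and should give 7-acetyl-4,6-bis(benzyloxy)-2-(hydroxymethyl)-2-phenyl-1-benzofuran-3(2H)-one F3. Appel iodination (PPh3, I2, imidazole, toluene, 60 °C) then leads to 9.

3. Step 11. The risk is capture of the pyrone methide by unreacted pyrone, outcompeting attack by the doubly acylated and therefore less nucleophilic arene. The fallback sets out from 16 and returns at 24, with the roles of the two partners reversed. Mannich reaction of 16 alone with Eschenmoser's salt (MeCN, rt) should give (2S)-6-[(dimethylamino)methyl]-5,7-dihydroxy-8-(3-methylbut-2-enoyl)-2-phenyl-2,3-dihydro-4H-chromen-4-one F4, kept as its hydroiodide. Heating F4 with pyrone 20 (1,4-dioxane, 80 °C) releases the ortho-quinone methide of the flavanone, which is trapped by C3 of the pyrone to give 24.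

**Further compounds**

F1 | step 7 | racemic 5,7-bis(benzyloxy)-8-(3-methylbut-2-enoyl)-2-phenyl-2,3-dihydro-4H-chromen-4-one | CC(C)=CC(=O)c1c(OCc2ccccc2)cc(OCc2ccccc2)c2C(=O)CC(c3ccccc3)Oc12
F2 | step 7 | (2R,4R)-5,7-bis(benzyloxy)-8-(3-methylbut-2-enoyl)-2-phenylchroman-4-ol | CC(C)=CC(=O)c1c(OCc2ccccc2)cc(OCc2ccccc2)c2[C@H](O)C[C@H](c3ccccc3)Oc12
F3 | step 5 | 7-acetyl-4,6-bis(benzyloxy)-2-(hydroxymethyl)-2-phenyl-1-benzofuran-3(2H)-one (racemic) | CC(=O)c1c(OCc2ccccc2)cc(OCc2ccccc2)c2C(=O)C(CO)(c3ccccc3)Oc12
F4 | step 11 | (2S)-6-[(dimethylamino)methyl]-5,7-dihydroxy-8-(3-methylbut-2-enoyl)-2-phenyl-2,3-dihydro-4H-chromen-4-one | CC(C)=CC(=O)c1c(O)c(CN(C)C)c(O)c2C(=O)C[C@@H](c3ccccc3)Oc12
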